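At one temperature throughout, the south-east flask is the north charge read at a later time, so I needed to know where that charge stops and how fast it gets there.

| flask | starting material | coupling partner | target | time |
|---|---|---|---|---|
| north | 0.500 M | 0.750 M |  |  |
| south-west | 0.250 M | 0.500 M |  |  |
| south | 0.500 M | 0.750 M | 0.250 M |  |
| east | 0.500 M | 1.50 M |  |  |
| south-east | 0.500 M | 0.750 M |  | 33 min |

| run | time / min | [target] / M |
|---|---|---|
| north run | 2.2 | 0.132 |
| north run | 4.4 | 0.207 |
| north run | 6.6 | 0.261 |
| north run | 8.8 | 0.319 |
| north run | 11 | 0.348 |
| south-west run | 2.2 | 0.049 |
| south-west run | 4.4 | 0.087 |
| south-west run | 6.6 | 0.118 |
| south-west run | 8.8 | 0.140 |
| south-west run | 11 | 0.158 |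
| south run | 2.2 | 0.375 |
| south run | 4.4 | 0.458 |
| south run | 6.6 | 0.521 |
| south run | 8.8 | 0.558 |
| south run | 11 | 0.603 |
| east run | 2.2 | 0.290 |
| east run | 4.4 | 0.417 |
| east run | 6.6 | 0.465 |
| east run | 8.8 | 0.493 |
| east run | 11 | 0.495 |

(standard deviation of a reading: 0.004 M)

- how the opening rate goes with [coupling partner] round the charge of the north run: the exponent of the rate at two percent of starting material gone to target
- how the opening rate goes with [starting material] round the charge of the north run: the exponent of the rate at two percent of starting material gone to target (one fixed amount of target, the same in the runs compared)
- the south-west run starts with 0.250 M less of starting material and of coupling partner than the north run, and with no target. Compared where both hold the same amount of starting material, once fifteen percent of what the south-west run was charged with has turned into target, is the south-west run faster, slower or alike (within a tenth)?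
- target in the south-east run at 33 min, as a share of the starting material charged

- Overall: starting material + coupling partner -> target.
- Constant volume, constant temperature.
- Readings of a species count what is bound in complexes too.
- "The second partner" is coupling partner.
- An order is taken over about fifteen percent of the charge, up and down.

I began with the end. In the north charge, 0.500 M of starting material meets 0.750 M of coupling partner, so starting material is the limiting reagent and the ceiling is 0.500 M of target. My doubt was an equilibrium short of that ceiling, but the east run read 99.0% of its charge at 11 min, so I kept the ceiling.

For the approach I used the pair constant, the ordinary second-order rate constant: the natural logarithm of the ratio of partner to starting material at a reading, over that ratio at the charge, divided by the excess of partner and by the time. The last north reading gave 0.206 /M/min.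

Target might have bent that figure, but the south run, charged with it, gained 0.353 M by 11 min, close to the 0.348 M of the north run. Falling partner might have bent it too, yet the first north reading gave 0.205 /M/min, the same within scatter.

The east run resisted: its first reading gave 0.297 /M/min, higher than the north figure, so partner seemed to count more than once. I could not compute that away. I kept the north constant, read at the very charge of the south-east flask, and accepted the risk. On it I reckoned 0.0346 M of starting material in the south-east flask at 33 min, a share of 93.1% as target.

The forecast, reckoned its own way, stood a little above mine: 94%, with orders of 1.4 in coupling partner and 0.7 in starting material, and the south-west run alike. It held that “target neither inhibits nor accelerates”.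

The flask gave 95.5% in the south-east run, orders of 1.6 in coupling partner and 0.52 in starting material, and the south-west run alike. The forecast's order in starting material was higher than the flask's.

    starting material + coupling partner → target (0.2694 /M/min)
    starting material + 2 coupling partner → target + coupling partner (0.8460 /M²/min)
    2 starting material ⇌ idle substrate dimer, settled at all times (6.370 /M)
    starting material + coupling partner ⇌ idle substrate-reagent adduct, settled at all times (1.330 /M)

Put back into the pair constant, the south-east share asks for 0.253 /M/min, more than the north reading. Carried to the south-west run, the north constant puts half of its charge at 7.86 min, against 7.23 min simulated. Both flasks ran ahead of a constant that counts coupling partner once. Round the north charge the order in coupling partner stood at 1.6, and it fell to 1.4 in the simulated run without the parking of starting material as idle substrate dimer.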